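## The problem

The target 20 is an achiral, linear heptamer of benzene rings held together only by six diaryl ether bonds and carrying eighteen free phenolic hydroxyls. The rings are lettered A to G along the chain, and C1 is the carbon whose ether oxygen points toward ring A (in ring A, the carbon bonded to the bridge to ring B). The bridges then run A C1–O–B C1, B C4–O–C C1, C C2–O–D C1, D C4–O–E C1, E C2–O–F C1 and F C4–O–G C1. Rings B, D and F are bridged para and rings C and E ortho, so C and E are pentaoxygenated benzenes with two ether bonds on neighbouring carbons, each crowded by oxygen substituents. There is no stereocentre, so only the oxygenation pattern of each ring and the order of ether bond formation need control. The free compound, with 3,4,5-trihydroxyphenyl triads on C, E and G and a phloroglucinol ring A, is oxidised by air, fastest under base. Every hydroxyl must therefore stay masked until the last step, and even the masked rings are electron-rich enough to be attacked by oxidants and electrophiles. Six hindered aryl–oxygen bonds call for nucleophilic aromatic substitution, which needs an electron-poor ring, the opposite of what the target offers. The resolving feature is that in each of rings B to G the carbon C4, para to C1, carries an oxygen: the next bridge on B, D and F, the middle hydroxyl of the triad on C, E and G. A formyl group at C4 makes C1–F electrophilic and later becomes that oxygen by aryl migration to a peracid oxygen; on rings C, E and G this exchange can wait until the heptamer is complete.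

## Retrosynthesis

**20 from 19 from 18.** The last bonds cut are fifteen O–CH3 bonds and three O–CHO bonds. 20 is traced to its pentadeca-O-methyl ether 19, whose three free hydroxyls (C4 of rings C, E, G) come from triformate 18. Methyl ethers are preferred to benzyl ethers because both aromatic starting materials (1 and 9) are sold with them in place and because they survive organolithium, hot carbonate, aqueous acid and peracid. The price is a Lewis-acid demethylation of fifteen ethers that must spare six diaryl ether bonds and exclude air. 19 is no simpler in skeleton than 20, but it is a stable compound that can be purified.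

**18 from 17.** The three formate oxygens on C C4, E C4 and G C4 are disconnected to carbon, giving trialdehyde 17. Making these C–O bonds ring by ring during chain growth would remove the acceptor from each ring as soon as it is in place and would carry three oxidation-prone phenols or their caps through every later step. Deferring the exchange keeps rings C, E and G electron-poor to the end and finishes all three in one operation. 17 has the skeleton of 18, but every ring B to G is now recognisable as a 4-oxybenzaldehyde, the retron for SNAr. The forward reaction must oxidise three hindered aldehydes with aryl rather than hydride migration and without hydroxylating ring A.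

**17 from 12 and 16.** The bond between the bridge oxygen on B C4 and C C1 is cut, giving dimer phenol 12 (rings A and B) and pentamer fluoride 16 (rings C to G), whose C C1–F lies para to the ring C formyl group. This cut, rather than one nearer the middle, keeps the peracid- and acid-sensitive ring A out of every step of the long branch. It also makes the last union one between a two-step phenol that can be used in excess and the valuable fluoride. The forward SNAr must occur at a carbon flanked by the C2 aryloxy group, with a phenoxide flanked by two methoxy groups, and must leave the formyl-activated ether carbons E C1 and G C1 alone.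

**16 from 15 from 8 and 14; 14 from 13 from 8 and 1.** Rings C–D and E–F are the same pair, so 16 unravels into two copies of one dimer, 8, and one molecule of 1. 16 comes from acetal 15 by hydrolysis; 15 is cut at D C4–O–E C1 into 8 and trimer dialdehyde 14; 14 comes from acetal 13, which is cut at F C4–O–G C1 into 8 and 1. In 8 the formyl group of the fluoro ring is carried as an acetal. As an acetal it does not activate the fluoride, so 8 reacts only through its phenol; aqueous acid then frees the aldehyde and arms the fluoride for the next union. Growth from the G end in pairs of "couple, unmask" is preferred to growth from ring A, which would need a peracid oxidation and a protecting-group exchange on every second ring of an ever larger chain. The forward steps ask for clean acetal hydrolysis next to electron-rich rings (ring A is not yet present) and for two SNAr unions.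

**8 from 6 from 5 and 1.** The ring D hydroxyl of 8 is exchanged for a formyl group, giving aldehyde 6, which is cut at the bridge oxygen–D C1 bond into phenol 5 and 1. The ortho bridge C C2–O–D C1, the most congested ether as seen from ring C, is thereby made at the unhindered fluoride carbon of 1. The oxidation of 6 to 8 is the only carbon-to-oxygen exchange that must be run with an acetal in the molecule, and it is placed on the smallest possible substrate.

**5 from 2 from 1.** 5 differs from 1 by an acetal and one hydroxyl ortho to fluorine. That C–O bond is cut back to C–H: metalation of acetal 2 between fluorine and methoxy, then boron, then peroxide. 2 has only two ring hydrogens and they are equivalent, so the regiochemical problem usual for pentaoxygenated benzenes does not arise.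

**12 from 10 from 9 and 1.** 12 comes from aldehyde 10 by the same formyl-to-hydroxyl exchange, and 10 is cut at A–O–B C1 into 9 and 1. All carbons of rings B to G thus come from 1 and ring A from 9.

## Roads not taken

**Alternative 1: ring E written by ring expansion of a four-membered ring.** The cut opens ring E at E C5–C6 and traces it to the racemic 4-vinylcyclobutenone A1, which already carries the ring D aryloxy group on its vinyl carbon. On heating, A1 would open to a dienylketene whose six-electron closure and tautomerisation give the D–E dimer phenol A2.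
- Merits: all five oxygens of ring E are placed without ambiguity and arrive differentiated (free E C5–OH, acetal-protected E C2–O, methyl at C3 and C4). The D–O–E ether comes in with the vinyl ether, and the key step is neutral and thermal.
- Weak points: A2 still needs methylation, unmasking of E C2–O and then a hindered ether bond to ring F by some other method. The whole sequence must be repeated for ring C. A benzene ring is built de novo for an oxygenation pattern that one metalation gives from 1 in the chosen plan.
- Comparison: in regiochemical certainty of the pentaoxygenated ring and in avoiding a late peracid this road is at least as good. The chosen plan sets against it a single commercial block for six rings, one reaction type for all six ether bonds and a fourteen-step count that a ring-by-ring construction cannot approach.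

**Alternative 2: ester tether and intramolecular Ullmann closure.** The cut is the C C2–O bond to ring D, made inside a seven-membered lactone. In the depside iodide A3, the ring D salicylate hydroxyl would displace the iodide at C C2 under copper mediation to give the depsidone A4; lactone opening and decarboxylation at D C6 would then erase the tether and leave C C3–OH.
- Merits: the closure is intramolecular and the ring type is well known. The tether oxygen ends as a hydroxyl the target needs.
- Weak points: an iodide at C C2 of a pentaoxygenated ring and a carboxyl at D C6 must be carried. Decarboxylation of a di-ortho-oxygenated benzoic acid at the heptamer stage is harsh. The tether helps one ether bond (two if repeated for E–F), while the others remain intermolecular couplings of electron-rich, hindered partners, where copper chemistry is weakest.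
- Comparison: for the bond C C2–O taken alone this road is more reliable than any intermolecular method. In the chosen plan, however, that bond is made early and easily on the unhindered fluoride of 1 (step 3). The bonds that are hard there, at C C1 and E C1, are ones a C3–O tether cannot reach.

**Alternative 3: benzannulation of ring D between two trimers.** Ring D is cut into a two-carbon piece (D C1, C2) and a four-carbon piece (D C3 to C6). Heating the ynol ether A5 (rings A–B–C) with the racemic 4-aryloxycyclobutenone A6 (rings E–F–G) would pass through a vinylketene, a [2+2] adduct and a dienylketene to the heptamer A7, with D C3–OH free and an ethyl ether at D C5.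
- Merits: it is the most convergent union conceivable (three rings plus three rings with the seventh formed between them). No C–O coupling is needed at ring D, and the regiochemistry is fixed by the polarity of the ynol ether.
- Weak points: A5 needs an aryl ynol ether on a di-ortho-substituted pentaoxygenated phenol, and A6 an aryloxy-substituted four-membered ring on an equally hindered phenol. Both are multistep and fragile. Each trimer still contains two hindered diaryl ethers that must come from another method, so the central difficulty is moved, not solved.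
- Comparison: in convergence at the centre and in freedom from late oxidation-state changes this road is better on paper. The chosen plan answers with its own convergence (2+1, 2+3, 2+5 with a repeated dimer) and with two commercial aromatics feeding one repeated, well-known substitution.

Key step: step 12

Assumption: the target has no stereocentre, so no SMILES string below needs stereodescriptors; 1, 9 and 2,2-dimethylpropane-1,3-diol are taken as purchased.

## Route

Step 1
Reactants: 1 4-fluoro-2,6-dimethoxybenzaldehyde
Product: 2 2-(4-fluoro-2,6-dimethoxyphenyl)-5,5-dimethyl-1,3-dioxane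
Conditions: 2,2-dimethylpropane-1,3-diol, p-TsOH·H2O (cat.), toluene, reflux, Dean–Stark; Et3N quench
Reagents that add atoms: 2,2-dimethylpropane-1,3-diol, OCC(C)(C)CO
Why: Acid-catalysed acetalisation driven by azeotropic removal of water; the neopentyl acetal resists base and organolithiums and, being no acceptor, leaves the para fluoride inert until it is hydrolysed.

Step 2
Reactants: 2 2-(4-fluoro-2,6-dimethoxyphenyl)-5,5-dimethyl-1,3-dioxane
Product: 5 3-(5,5-dimethyl-1,3-dioxan-2-yl)-6-fluoro-2,4-dimethoxyphenol, via aryllithium 3 (not isolated), via dimethyl arylboronate 4 (not isolated)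
Conditions: s-BuLi, THF, −78 °C; B(OMe)3, −78 to 0 °C; 30% H2O2, aq NaOH, 0 °C to rt
Reagents that add atoms: hydrogen peroxide, OO (phenol oxygen of 5); sec-butyllithium, [Li]C(C)CC (lithium of 3); trimethyl borate, COB(OC)OC (boron and methoxy groups of 4)
Why: Directed ortho-metalation at the carbon between F and OMe (the two ring hydrogens of 2 are equivalent, so only one aryllithium can form), borate trapping and alkaline peroxide oxidation of the aryl–boron bond; boron is attached at −78 °C before the ortho-fluoroaryllithium can lose LiF.

Step 3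
Reactants: 5 3-(5,5-dimethyl-1,3-dioxan-2-yl)-6-fluoro-2,4-dimethoxyphenol; 1 4-fluoro-2,6-dimethoxybenzaldehyde
Product: 6 4-[3-(5,5-dimethyl-1,3-dioxan-2-yl)-6-fluoro-2,4-dimethoxyphenoxy]-2,6-dimethoxybenzaldehyde
Conditions: K2CO3, DMF, 90 °C, Ar
Reagents that add atoms: none
Why: SNAr of a phenoxide on a para-fluorobenzaldehyde; the fluoride of 5 cannot compete because its ring carries the acetal, and the electrophilic carbon of 1 has two ortho hydrogens, so the ortho bridge is made at an unhindered centre.

Step 4
Reactants: 6 4-[3-(5,5-dimethyl-1,3-dioxan-2-yl)-6-fluoro-2,4-dimethoxyphenoxy]-2,6-dimethoxybenzaldehyde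
Product: 8 4-[3-(5,5-dimethyl-1,3-dioxan-2-yl)-6-fluoro-2,4-dimethoxyphenoxy]-2,6-dimethoxyphenol, via aryl formate 7 (not isolated)
Conditions: m-CPBA, Na2HPO4 (solid), CH2Cl2, 0 °C to rt; aq Na2S2O3 wash; K2CO3 (cat.), MeOH, rt
Reagents that add atoms: 3-chloroperoxybenzoic acid, OOC(=O)c1cccc(Cl)c1
Why: Dakin-type Baeyer–Villiger oxidation (aryl migration favoured by two ortho methoxy groups and the para aryloxy group) followed by formate methanolysis; the solid phosphate buffer keeps acid from the acetal, which has no carbonyl to oxidise.

Step 5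
Reactants: 9 2,4,6-trimethoxyphenol; 1 4-fluoro-2,6-dimethoxybenzaldehyde
Product: 10 2,6-dimethoxy-4-(2,4,6-trimethoxyphenoxy)benzaldehyde
Conditions: K2CO3, DMF, 100 °C, Ar
Reagents that add atoms: none
Why: SNAr of the di-ortho-methoxy phenoxide on the para-fluorobenzaldehyde; argon protects the electron-rich phenoxide from air.

Step 6
Reactants: 10 2,6-dimethoxy-4-(2,4,6-trimethoxyphenoxy)benzaldehyde
Product: 12 2,6-dimethoxy-4-(2,4,6-trimethoxyphenoxy)phenol, via aryl formate 11 (not isolated)
Conditions: m-CPBA, Na2HPO4 (solid), CH2Cl2, 0 °C to rt; aq Na2S2O3 wash; K2CO3 (cat.), MeOH, rt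
Reagents that add atoms: 3-chloroperoxybenzoic acid, OOC(=O)c1cccc(Cl)c1
Why: Dakin-type Baeyer–Villiger oxidation and methanolysis as in step 4; it also serves as a small-scale test that carbonyl oxidation outruns peracid attack on ring A.

Step 7
Reactants: 8 4-[3-(5,5-dimethyl-1,3-dioxan-2-yl)-6-fluoro-2,4-dimethoxyphenoxy]-2,6-dimethoxyphenol; 1 4-fluoro-2,6-dimethoxybenzaldehyde
Product: 13 4-{4-[3-(5,5-dimethyl-1,3-dioxan-2-yl)-6-fluoro-2,4-dimethoxyphenoxy]-2,6-dimethoxyphenoxy}-2,6-dimethoxybenzaldehyde (rings E, F, G; fluoride at E C1, acetal at E C4, formyl at G C4)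
Conditions: K2CO3, DMF, 90 °C, Ar
Reagents that add atoms: none
Why: SNAr; here 8 supplies rings E and F and 1 becomes ring G, and the ring E fluoride stays dormant because its para carbon is an acetal.

Step 8
Reactants: 13 E–F–G trimer acetal
Product: 14 4-fluoro-3-[4-(4-formyl-3,5-dimethoxyphenoxy)-3,5-dimethoxyphenoxy]-2,6-dimethoxybenzaldehyde (rings E, F, G; fluoride at E C1, formyl at E C4 and G C4)
Conditions: 1 M aq HCl, THF, rt
Reagents that add atoms: water, O
Why: Acid hydrolysis of an aryl acetal whose oxocarbenium ion is stabilised by two ortho methoxy groups; freeing the formyl group switches on the E C1 fluoride, and ring A is not yet present to intercept the cation.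

Step 9
Reactants: 8 4-[3-(5,5-dimethyl-1,3-dioxan-2-yl)-6-fluoro-2,4-dimethoxyphenoxy]-2,6-dimethoxyphenol; 14 E–F–G trimer dialdehyde
Product: 15 pentamer of rings C to G with fluoride at C C1, 5,5-dimethyl-1,3-dioxan-2-yl at C C4, formyl at E C4 and G C4 and methoxy at C3 and C5 of every ring
Conditions: Cs2CO3, DMSO, 80 °C, Ar
Reagents that add atoms: none
Why: SNAr at E C1; 8 now supplies rings C and D, and fluoride is displaced far faster than aryloxide (element effect of SNAr), so the formyl-activated ether carbon G C1 should survive at this temperature.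

Step 10
Reactants: 15 C-to-G pentamer acetal
Product: 16 pentamer of rings C to G with fluoride at C C1, formyl at C4 of rings C, E and G and methoxy at C3 and C5 of every ring
Conditions: 1 M aq HCl, THF, rt
Reagents that add atoms: water, O
Why: Acetal hydrolysis as in step 8; it arms the last fluoride, at C C1.

Step 11
Reactants: 12 2,6-dimethoxy-4-(2,4,6-trimethoxyphenoxy)phenol; 16 C-to-G pentamer trialdehyde
Product: 17 heptamer trialdehyde with formyl at C4 of rings C, E and G and methoxy at A C2, C4, C6 and at C3 and C5 of rings B to G
Conditions: 12 (excess), Cs2CO3, DMSO, 80–90 °C, Ar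
Reagents that add atoms: none
Why: SNAr at C C1 para to the ring C formyl group; the cheap phenol is used in excess to drive the hindered union, and ring A enters only now, after the last acidic step.

Step 12
Reactants: 17 heptamer trialdehyde
Product: 18 heptamer triformate with formyloxy at C4 of rings C, E and G
Conditions: m-CPBA (dried, about 1.5 equiv per CHO), Na2HPO4 (solid), CH2Cl2, 0 °C to rt, dark; cold aq Na2S2O3 wash
Reagents that add atoms: 3-chloroperoxybenzoic acid, OOC(=O)c1cccc(Cl)c1
Why: The peracid adds to each formyl carbon to give a Criegee adduct, from which the aryl carbon C4 migrates to the proximal peroxide oxygen as 3-chlorobenzoate leaves, giving the aryl formate. The closest known reaction is the Dakin-type Baeyer–Villiger oxidation of 2,6-dialkoxybenzaldehydes to aryl formates, as already used in steps 4 and 6. No ring is closed and no stereocentre is formed; three aryl C–O bonds replace three aryl C–C bonds. Aryl must migrate in preference to hydride, and this is secured on each of rings C, E and G by two ortho methoxy groups and a para aryloxy group, which stabilise the electron-poor migrating terminus. Carbonyl oxidation must also outrun ring oxidation; the most exposed ring is A, with two free activated positions, and it has already met the same reagent in step 6, while cold, buffered, anhydrous conditions and a limited excess keep the margin. The three sites are insulated from one another by ether oxygens, so the first migration should not slow the others. The products stay as formates, so no free para-aryloxyphenol is offered to the peracid and quinone formation with chain cleavage is avoided.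

Step 13
Reactants: 18 heptamer triformate
Product: 19 heptamer triphenol, the pentadeca-O-methyl ether of the target with free OH at C4 of rings C, E and G
Conditions: K2CO3 (cat.), degassed MeOH/THF, 0 °C to rt, Ar; AcOH quench
Reagents that add atoms: none
Why: Base-catalysed transesterification of aryl formates, which are among the most labile esters; air is excluded because the freed phenols are para-aryloxy phenols.

Step 14
Reactants: 19 heptamer triphenol pentadecamethyl ether
Product: 20 target heptamer CNP0292517.0 with eighteen free hydroxyls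
Conditions: BBr3 (large excess), CH2Cl2, −78 °C to rt, Ar; MeOH then H2O at −78 °C; degassed reversed-phase purification
Reagents that add atoms: none
Why: Lewis-acid cleavage of aryl methyl ethers (boron on oxygen, bromide attack at methyl); diaryl ether bonds are inert because neither aryl carbon can undergo that substitution, and the air-sensitive product is handled under argon.

## Compound list

1 | 4-fluoro-2,6-dimethoxybenzaldehyde | COc1cc(F)cc(OC)c1C=O | starting material
2 | 2-(4-fluoro-2,6-dimethoxyphenyl)-5,5-dimethyl-1,3-dioxane | COc1cc(F)cc(OC)c1C1OCC(C)(C)CO1 | intermediate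
3 | [3-(5,5-dimethyl-1,3-dioxan-2-yl)-6-fluoro-2,4-dimethoxyphenyl]lithium | [Li]c1c(F)cc(OC)c(C2OCC(C)(C)CO2)c1OC | intermediate
4 | dimethyl [3-(5,5-dimethyl-1,3-dioxan-2-yl)-6-fluoro-2,4-dimethoxyphenyl]boronate | COB(OC)c1c(F)cc(OC)c(C2OCC(C)(C)CO2)c1OC | intermediate
5 | 3-(5,5-dimethyl-1,3-dioxan-2-yl)-6-fluoro-2,4-dimethoxyphenol | Oc1c(F)cc(OC)c(C2OCC(C)(C)CO2)c1OC | intermediate
6 | 4-[3-(5,5-dimethyl-1,3-dioxan-2-yl)-6-fluoro-2,4-dimethoxyphenoxy]-2,6-dimethoxybenzaldehyde | COc1cc(Oc2c(F)cc(OC)c(C3OCC(C)(C)CO3)c2OC)cc(OC)c1C=O | intermediate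
7 | 4-[3-(5,5-dimethyl-1,3-dioxan-2-yl)-6-fluoro-2,4-dimethoxyphenoxy]-2,6-dimethoxyphenyl formate | COc1cc(Oc2c(F)cc(OC)c(C3OCC(C)(C)CO3)c2OC)cc(OC)c1OC=O | intermediate
8 | 4-[3-(5,5-dimethyl-1,3-dioxan-2-yl)-6-fluoro-2,4-dimethoxyphenoxy]-2,6-dimethoxyphenol | COc1cc(Oc2c(F)cc(OC)c(C3OCC(C)(C)CO3)c2OC)cc(OC)c1O | intermediate
9 | 2,4,6-trimethoxyphenol | COc1cc(OC)c(O)c(OC)c1 | starting material
10 | 2,6-dimethoxy-4-(2,4,6-trimethoxyphenoxy)benzaldehyde | COc1cc(OC)c(Oc2cc(OC)c(C=O)c(OC)c2)c(OC)c1 | intermediate
11 | 2,6-dimethoxy-4-(2,4,6-trimethoxyphenoxy)phenyl formate | COc1cc(OC)c(Oc2cc(OC)c(OC=O)c(OC)c2)c(OC)c1 | intermediate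
12 | 2,6-dimethoxy-4-(2,4,6-trimethoxyphenoxy)phenol | COc1cc(OC)c(Oc2cc(OC)c(O)c(OC)c2)c(OC)c1 | intermediate
13 | 4-{4-[3-(5,5-dimethyl-1,3-dioxan-2-yl)-6-fluoro-2,4-dimethoxyphenoxy]-2,6-dimethoxyphenoxy}-2,6-dimethoxybenzaldehyde | Fc1cc(OC)c(C2OCC(C)(C)CO2)c(OC)c1Oc1cc(OC)c(Oc2cc(OC)c(C=O)c(OC)c2)c(OC)c1 | intermediate
14 | 4-fluoro-3-[4-(4-formyl-3,5-dimethoxyphenoxy)-3,5-dimethoxyphenoxy]-2,6-dimethoxybenzaldehyde | Fc1cc(OC)c(C=O)c(OC)c1Oc1cc(OC)c(Oc2cc(OC)c(C=O)c(OC)c2)c(OC)c1 | intermediate
15 | C-to-G pentamer: fluoride at C C1, 5,5-dimethyl-1,3-dioxan-2-yl at C C4, formyl at E C4 and G C4, methoxy at C3 and C5 of every ring | Fc1cc(OC)c(C2OCC(C)(C)CO2)c(OC)c1Oc1cc(OC)c(Oc2cc(OC)c(C=O)c(OC)c2Oc2cc(OC)c(Oc3cc(OC)c(C=O)c(OC)c3)c(OC)c2)c(OC)c1 | intermediate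
16 | C-to-G pentamer trialdehyde: fluoride at C C1, formyl at C4 of rings C, E and G, methoxy at C3 and C5 of every ring | Fc1cc(OC)c(C=O)c(OC)c1Oc1cc(OC)c(Oc2cc(OC)c(C=O)c(OC)c2Oc2cc(OC)c(Oc3cc(OC)c(C=O)c(OC)c3)c(OC)c2)c(OC)c1 | intermediate
17 | heptamer trialdehyde: formyl at C4 of rings C, E and G, fifteen methoxy groups | COc1cc(OC)c(Oc2cc(OC)c(Oc3cc(OC)c(C=O)c(OC)c3Oc3cc(OC)c(Oc4cc(OC)c(C=O)c(OC)c4Oc4cc(OC)c(Oc5cc(OC)c(C=O)c(OC)c5)c(OC)c4)c(OC)c3)c(OC)c2)c(OC)c1 | intermediate
18 | heptamer triformate: formyloxy at C4 of rings C, E and G, fifteen methoxy groups | COc1cc(OC)c(Oc2cc(OC)c(Oc3cc(OC)c(OC=O)c(OC)c3Oc3cc(OC)c(Oc4cc(OC)c(OC=O)c(OC)c4Oc4cc(OC)c(Oc5cc(OC)c(OC=O)c(OC)c5)c(OC)c4)c(OC)c3)c(OC)c2)c(OC)c1 | intermediate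
19 | heptamer triphenol: free OH at C4 of rings C, E and G, fifteen methoxy groups | COc1cc(OC)c(Oc2cc(OC)c(Oc3cc(OC)c(O)c(OC)c3Oc3cc(OC)c(Oc4cc(OC)c(O)c(OC)c4Oc4cc(OC)c(Oc5cc(OC)c(O)c(OC)c5)c(OC)c4)c(OC)c3)c(OC)c2)c(OC)c1 | intermediate
20 | CNP0292517.0, heptameric phlorotannin with eighteen free hydroxyls | Oc1cc(O)c(Oc2cc(O)c(Oc3cc(O)c(O)c(O)c3Oc3cc(O)c(Oc4cc(O)c(O)c(O)c4Oc4cc(O)c(Oc5cc(O)c(O)c(O)c5)c(O)c4)c(O)c3)c(O)c2)c(O)c1 | target

## Step count and least certain steps

Total step count: 14. Longest linear sequence: 12 steps (steps 1 to 4, then 7 to 14); steps 5 and 6 form the short branch to 12.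

**Step 12 (key step).** The likely failure is peracid attack on the electron-rich rings, above all hydroxylation of ring A at its two free positions, competing with the slowest of the three carbonyl oxidations. A second failure is partial loss of a formate, after which the freed para-aryloxyphenol is oxidised to a quinone with cleavage of the chain. The fallback keeps the threefold oxidation but lets the peracid never meet ring A; it sets out from 16 and returns to the route at 20. 16 is joined under the conditions of step 11 with commercial 4-bromo-2,6-dimethoxyphenol in place of 12 to give the B-to-G hexamer bromide trialdehyde F1. The same buffered peracid oxidation gives the hexamer bromide triformate F2, and methanolysis as in step 13 gives the hexamer bromide triphenol F3. MeI and K2CO3 in acetone cap the three phenols to give the permethylated hexamer bromide F4. Ullmann-type coupling of F4 with 9 (CuI, picolinic acid, K3PO4, DMSO, 100 °C) attaches ring A last and gives the octadeca-O-methyl heptamer F5, which BBr3 as in step 14 converts to 20.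

**Step 11 (and, to a lesser degree, step 9).** Substitution at C C1 is slowed by the neighbouring C2 aryloxy group and by the two methoxy groups around the phenoxide oxygen. During a slow reaction the phenoxide may instead attack the formyl-activated ether carbons E C1 and G C1, and such ether exchange would scramble the chain. The fallback removes the activation from rings that no longer need it; it sets out from 15 and returns at 20. The two formyl groups of 15 are oxidised with buffered m-CPBA (acetal retained as in step 4) to the pentamer diformate F6, methanolysed to the pentamer diphenol F7 and capped with MeI and K2CO3 to give the pentamer bis(methyl ether) acetal F8. Hydrolysis as in step 10 gives the pentamer fluoride monoaldehyde F9, in which only ring C is activated, so the union with excess 12 can be forced at higher temperature without exchange and gives the heptamer monoaldehyde F10. A single Baeyer–Villiger oxidation gives the heptamer monoformate F11, methanolysis gives the heptamer monophenol F12, and BBr3 as in step 14 gives 20.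

**Step 4.** Acid from the spent peracid or adventitious water may open the acetal, after which the ring C aldehyde is oxidised as well and the block loses its switch. The fallback makes the D-ring oxygen without any peracid; it sets out from 5 and returns at 8. Commercial 4-bromo-2,6-dimethoxyphenol is benzylated (BnBr, K2CO3, DMF) to 2-(benzyloxy)-5-bromo-1,3-dimethoxybenzene F13. Copper-catalysed coupling of 5 with F13 (CuI, picolinic acid, K3PO4, DMSO, 100 °C) gives the benzyl ether of the dimer phenol F14, and hydrogenolysis (H2, Pd/C, EtOAc, trace Et3N) gives 8.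

**Step 2.** The ortho-fluoroaryllithium may lose LiF to an aryne before boron is attached, or metalation may stay incomplete. The fallback avoids the aryllithium; it sets out from 2 and returns at 5. NBS in MeCN over NaHCO3 brominates the only kind of free ring position and gives the aryl bromide acetal F15. Miyaura borylation (B2pin2, Pd(dppf)Cl2, KOAc, dioxane, 90 °C) gives the pinacol boronate F16, and H2O2 with aqueous NaOH gives 5.

**Step 14.** Cleavage may stop short at the most hindered methoxy groups, and the free polyphenol may be oxidised by air during isolation, so that mixtures result that cannot be separated as free phenols. The fallback isolates the product in protected form; it sets out from 19 and returns at 20. After BBr3 and methanol quench the crude material is acetylated in the same flask (Ac2O, pyridine, DMAP) to the octadecaacetate F17, which is stable to air and chromatography and separates from under-demethylated material. Acid methanolysis (HCl in MeOH, generated from AcCl, under argon) then gives 20.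

## Further compounds

F1 | step 12 | B-to-G hexamer bromide trialdehyde (Br at B C1, formyl at C4 of rings C, E, G) | Brc1cc(OC)c(Oc2cc(OC)c(C=O)c(OC)c2Oc2cc(OC)c(Oc3cc(OC)c(C=O)c(OC)c3Oc3cc(OC)c(Oc4cc(OC)c(C=O)c(OC)c4)c(OC)c3)c(OC)c2)c(OC)c1
F2 | step 12 | hexamer bromide triformate | Brc1cc(OC)c(Oc2cc(OC)c(OC=O)c(OC)c2Oc2cc(OC)c(Oc3cc(OC)c(OC=O)c(OC)c3Oc3cc(OC)c(Oc4cc(OC)c(OC=O)c(OC)c4)c(OC)c3)c(OC)c2)c(OC)c1
F3 | step 12 | hexamer bromide triphenol | Brc1cc(OC)c(Oc2cc(OC)c(O)c(OC)c2Oc2cc(OC)c(Oc3cc(OC)c(O)c(OC)c3Oc3cc(OC)c(Oc4cc(OC)c(O)c(OC)c4)c(OC)c3)c(OC)c2)c(OC)c1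
F4 | step 12 | permethylated hexamer bromide | Brc1cc(OC)c(Oc2cc(OC)c(OC)c(OC)c2Oc2cc(OC)c(Oc3cc(OC)c(OC)c(OC)c3Oc3cc(OC)c(Oc4cc(OC)c(OC)c(OC)c4)c(OC)c3)c(OC)c2)c(OC)c1
F5 | step 12 | octadeca-O-methyl heptamer | COc1cc(OC)c(Oc2cc(OC)c(Oc3cc(OC)c(OC)c(OC)c3Oc3cc(OC)c(Oc4cc(OC)c(OC)c(OC)c4Oc4cc(OC)c(Oc5cc(OC)c(OC)c(OC)c5)c(OC)c4)c(OC)c3)c(OC)c2)c(OC)c1
F6 | step 11 | pentamer diformate (acetal at C C4, formyloxy at E C4 and G C4) | Fc1cc(OC)c(C2OCC(C)(C)CO2)c(OC)c1Oc1cc(OC)c(Oc2cc(OC)c(OC=O)c(OC)c2Oc2cc(OC)c(Oc3cc(OC)c(OC=O)c(OC)c3)c(OC)c2)c(OC)c1
F7 | step 11 | pentamer diphenol (acetal at C C4, OH at E C4 and G C4) | Fc1cc(OC)c(C2OCC(C)(C)CO2)c(OC)c1Oc1cc(OC)c(Oc2cc(OC)c(O)c(OC)c2Oc2cc(OC)c(Oc3cc(OC)c(O)c(OC)c3)c(OC)c2)c(OC)c1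
F8 | step 11 | pentamer bis(methyl ether) acetal | Fc1cc(OC)c(C2OCC(C)(C)CO2)c(OC)c1Oc1cc(OC)c(Oc2cc(OC)c(OC)c(OC)c2Oc2cc(OC)c(Oc3cc(OC)c(OC)c(OC)c3)c(OC)c2)c(OC)c1
F9 | step 11 | pentamer fluoride monoaldehyde (formyl at C C4 only) | Fc1cc(OC)c(C=O)c(OC)c1Oc1cc(OC)c(Oc2cc(OC)c(OC)c(OC)c2Oc2cc(OC)c(Oc3cc(OC)c(OC)c(OC)c3)c(OC)c2)c(OC)c1
F10 | step 11 | heptamer monoaldehyde (formyl at C C4, seventeen methoxy groups) | COc1cc(OC)c(Oc2cc(OC)c(Oc3cc(OC)c(C=O)c(OC)c3Oc3cc(OC)c(Oc4cc(OC)c(OC)c(OC)c4Oc4cc(OC)c(Oc5cc(OC)c(OC)c(OC)c5)c(OC)c4)c(OC)c3)c(OC)c2)c(OC)c1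
F11 | step 11 | heptamer monoformate | COc1cc(OC)c(Oc2cc(OC)c(Oc3cc(OC)c(OC=O)c(OC)c3Oc3cc(OC)c(Oc4cc(OC)c(OC)c(OC)c4Oc4cc(OC)c(Oc5cc(OC)c(OC)c(OC)c5)c(OC)c4)c(OC)c3)c(OC)c2)c(OC)c1
F12 | step 11 | heptamer monophenol (OH at C C4, seventeen methoxy groups) | COc1cc(OC)c(Oc2cc(OC)c(Oc3cc(OC)c(O)c(OC)c3Oc3cc(OC)c(Oc4cc(OC)c(OC)c(OC)c4Oc4cc(OC)c(Oc5cc(OC)c(OC)c(OC)c5)c(OC)c4)c(OC)c3)c(OC)c2)c(OC)c1
F13 | step 4 | 2-(benzyloxy)-5-bromo-1,3-dimethoxybenzene | COc1cc(Br)cc(OC)c1OCc1ccccc1
F14 | step 4 | benzyl ether of dimer phenol 8 | COc1cc(Oc2c(F)cc(OC)c(C3OCC(C)(C)CO3)c2OC)cc(OC)c1OCc1ccccc1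
F15 | step 2 | 2-(3-bromo-4-fluoro-2,6-dimethoxyphenyl)-5,5-dimethyl-1,3-dioxane | COc1cc(F)c(Br)c(OC)c1C1OCC(C)(C)CO1
F16 | step 2 | 2-[3-(5,5-dimethyl-1,3-dioxan-2-yl)-6-fluoro-2,4-dimethoxyphenyl]-4,4,5,5-tetramethyl-1,3,2-dioxaborolane | COc1cc(F)c(B2OC(C)(C)C(C)(C)O2)c(OC)c1C1OCC(C)(C)CO1
F17 | step 14 | octadecaacetate of the target | CC(=O)Oc1cc(OC(C)=O)c(Oc2cc(OC(C)=O)c(Oc3cc(OC(C)=O)c(OC(C)=O)c(OC(C)=O)c3Oc3cc(OC(C)=O)c(Oc4cc(OC(C)=O)c(OC(C)=O)c(OC(C)=O)c4Oc4cc(OC(C)=O)c(Oc5cc(OC(C)=O)c(OC(C)=O)c(OC(C)=O)c5)c(OC(C)=O)c4)c(OC(C)=O)c3)c(OC(C)=O)c2)c(OC(C)=O)c1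
A1 | alternative 1 | racemic 4-{1-[4-(benzyloxy)-2,6-dimethoxyphenoxy]ethenyl}-2,3-dimethoxy-4-(methoxymethoxy)cyclobut-2-en-1-one | COCOC1(C(=C)Oc2c(OC)cc(OCc3ccccc3)cc2OC)C(OC)=C(OC)C1=O
A2 | alternative 1 | D–E dimer phenol with free E C5–OH, methoxymethyl ether at E C2–O and benzyl ether at D C1–O | COCOc1c(OC)c(OC)c(O)cc1Oc1c(OC)cc(OCc2ccccc2)cc1OC
A3 | alternative 2 | depside iodide (iodide at C C2, ester from C C3–O to D C6, free D C1–OH) | COc1cc(OC)c(Oc2cc(OC)c(Oc3cc(OC)c(OC)c(OC(=O)c4c(O)cc(OC)c(Oc5cc(OC)c(OC)c(OC)c5Oc5cc(OC)c(Oc6cc(OC)c(OC)c(OC)c6)c(OC)c5)c4OC)c3I)c(OC)c2)c(OC)c1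
A4 | alternative 2 | heptamer depsidone bridging rings C and D | COc1cc(OC)c(Oc2cc(OC)c(Oc3cc(OC)c(OC)c4OC(=O)c5c(Oc34)cc(OC)c(Oc6cc(OC)c(OC)c(OC)c6Oc6cc(OC)c(Oc7cc(OC)c(OC)c(OC)c7)c(OC)c6)c5OC)c(OC)c2)c(OC)c1
A5 | alternative 3 | A–B–C trimer ethynyl ether at C C2–O | COc1cc(OC)c(Oc2cc(OC)c(Oc3cc(OC)c(OC)c(OC)c3OC#C)c(OC)c2)c(OC)c1
A6 | alternative 3 | racemic 3-ethoxy-4-aryloxycyclobut-2-en-1-one on E C1–O of the E–F–G trimer | CCOC1=CC(=O)C1Oc1cc(OC)c(OC)c(OC)c1Oc1cc(OC)c(Oc2cc(OC)c(OC)c(OC)c2)c(OC)c1
A7 | alternative 3 | heptamer with free D C3–OH and ethyl ether at D C5 | COc1cc(OC)c(Oc2cc(OC)c(Oc3cc(OC)c(OC)c(OC)c3Oc3cc(O)c(Oc4cc(OC)c(OC)c(OC)c4Oc4cc(OC)c(Oc5cc(OC)c(OC)c(OC)c5)c(OC)c4)c(OCC)c3)c(OC)c2)c(OC)c1
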